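**Retrosynthetic overview**

1. The two ring carbonyls of target 21 are uncovered late from lower-level handles: C2=O from a C2 carboxyl (oxidative decarboxylation, then hemiaminal oxidation) and C4=O from a C4 nitro group (Nef reaction); the N-acyl chain comes from acid 5.
2. Pyrrolidine 13 ⇐ imino ester 11 + 2-methyl-1-nitropropene 12: one catalytic asymmetric (3+2) cycloaddition makes C2–C3 and C4–C5, the quaternary C3 and the C5 stereocentre. It is the only ring-forming event.
3. Enabling feature: in the ring N1–C2–C3–C4–C5 the two C–C bonds β to nitrogen flank the C3 (gem-dimethyl)–C4 (oxygenated) pair, so the ring is an azomethine ylide (C2–N1–C5) plus a dimethylketene-equivalent alkene (C3=C4). C3 carries no hydrogen, so the nitroalkene has no geometry to control and a later cation at C2 cannot drain to an enamide.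
4. Imine 11 ⇐ aldehyde 9 + glycine tert-butyl ester; 9 and 5 ⇐ antipodal N-crotonoyl sultams by auxiliary-controlled 1,4-addition of LiCCl3.

Key step: step 8

Assumption: LiCCl3 is taken to add to the Cβ-Si face of the lithium-chelated s-cis N-crotonoyl (2R)-sultam (Cβ-Re face of its antipode); if the sense proves opposite, the two sultam antipodes exchange roles between steps 1–2 and 4–5.

Assumption: (R)-DTBM-Segphos is taken to deliver the (2R,5R) series in step 8 (otherwise its antipode is used); the C4 configuration of 13 and 15 is inconsequential because C4 becomes the ketone carbon.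

**Step 1**
Reactants: 1 (2R)-bornane-10,2-sultam; 2 (E)-but-2-enoyl chloride
Product: 3 (2R)-N-[(E)-but-2-enoyl]bornane-10,2-sultam
Conditions: NaH, toluene, 0 °C to rt
Reagents that add atoms: none
Why: N-acylation of the sodium salt of the sultam with an acid chloride is the standard amide-forming entry to N-enoyl sultams and creates no stereocentre.

**Step 2**
Reactants: 3
Product: 4 (2R)-N-[(3S)-4,4,4-trichloro-3-methylbutanoyl]bornane-10,2-sultam
Conditions: CHCl3, LiN(SiMe3)2, THF, −78 °C; AcOH quench at −78 °C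
Reagents that add atoms: chloroform, ClC(Cl)Cl
Why: Auxiliary-controlled Michael (1,4-) addition of trichloromethyllithium to the chelated N-enoyl sultam should place CCl3 on the Cβ-Si face and set the (3S) centre, the cold quench guarding against retro-addition and carbene formation.

**Step 3**
Reactants: 4
Product: 5 (3S)-4,4,4-trichloro-3-methylbutanoic acid
Conditions: LiOH, H2O2, THF/H2O, 0 °C; Na2SO3; then aq. HCl
Reagents that add atoms: hydrogen peroxide, OO
Why: Hydroperoxide-mediated hydrolysis of the N-acyl sultam (exocyclic acyl cleavage) should free the acid and return auxiliary 1, the weakly basic nucleophile limiting E1cB loss of the CCl3 group and leaving the β-stereocentre untouched.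

**Step 4**
Reactants: 6 (2S)-bornane-10,2-sultam; 2 (E)-but-2-enoyl chloride
Product: 7 (2S)-N-[(E)-but-2-enoyl]bornane-10,2-sultam
Conditions: NaH, toluene, 0 °C to rt
Reagents that add atoms: none
Why: Same N-acylation as step 1 in the antipodal auxiliary series.

**Step 5**
Reactants: 7
Product: 8 (2S)-N-[(3R)-4,4,4-trichloro-3-methylbutanoyl]bornane-10,2-sultam
Conditions: CHCl3, LiN(SiMe3)2, THF, −78 °C; AcOH quench at −78 °C
Reagents that add atoms: chloroform, ClC(Cl)Cl
Why: The same auxiliary-controlled Michael addition as step 2 on the antipodal enoyl sultam should set the (3R) centre.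

**Step 6**
Reactants: 8
Product: 9 (3R)-4,4,4-trichloro-3-methylbutanal
Conditions: iBu2AlH, CH2Cl2, −78 °C; then aq. potassium sodium tartrate
Reagents that add atoms: none
Why: Partial reduction of the N-acyl sultam should stop at the chelated tetrahedral aluminate, which collapses to the aldehyde and auxiliary 6 on work-up; the (3R) centre is β to the carbonyl and cannot epimerize.

**Step 7**
Reactants: 9 (3R)-4,4,4-trichloro-3-methylbutanal; 10 glycine tert-butyl ester hydrochloride
Product: 11 tert-butyl N-[(1E,3R)-4,4,4-trichloro-3-methylbutylidene]glycinate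
Conditions: Et3N, MgSO4, CH2Cl2, rt; crude imine used at once
Reagents that add atoms: none
Why: Condensation of an aldehyde with an α-amino ester (imine formation) should give the E-imino ester, which is used without storage because aliphatic imino esters tautomerize and hydrolyse.

**Step 8**
Reactants: 11 tert-butyl N-[(1E,3R)-4,4,4-trichloro-3-methylbutylidene]glycinate; 12 2-methyl-1-nitroprop-1-ene
Product: 13 tert-butyl (2R,4S,5R)-3,3-dimethyl-4-nitro-5-[(2R)-3,3,3-trichloro-2-methylpropyl]pyrrolidine-2-carboxylate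
Conditions: Cu(CH3CN)4PF6 (5 mol%), (R)-DTBM-Segphos (5.5 mol%), Et3N (10 mol%), THF, −20 °C
Reagents that add atoms: none
Why: Et3N deprotonates the copper-bound imino ester 11 to the N,O-chelated azomethine ylide (C2–N1–C5), whose nucleophilic C2 adds to the β-carbon C3 of nitroalkene 12 while the resulting nitronate carbon C4 attacks the imine carbon C5, so that C2–C3 and C4–C5 form in one catalytic cycle. The closest known reaction type is the catalytic asymmetric 1,3-dipolar cycloaddition of metallo-azomethine ylides of α-imino esters with nitroalkenes. The pyrrolidine ring closes by a (3+2) cycloaddition, which in its stepwise description is a Michael addition followed by a 5-endo-trig nitro-Mannich closure. C2 and C5 are set together by the chiral bisphosphine on copper, which shields one face of the syn (W-shaped) ylide and enforces the 2,5-cis relationship, so that fixing C2 as R fixes C5 as R; C4 follows from exo approach of the nitro group and is inconsequential, and the remote (R) centre of the side chain is a spectator. The step needs regioselectivity (C2 to CMe2, C5 to C–NO2), secured by the polarization of the nitroalkene, and enantiofacial selectivity, secured by the ligand. Monovalent copper bound to a bisphosphine at −20 °C should not abstract chlorine from the CCl3 group.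

**Step 9**
Reactants: 13 tert-butyl (2R,4S,5R)-3,3-dimethyl-4-nitro-5-[(2R)-3,3,3-trichloro-2-methylpropyl]pyrrolidine-2-carboxylate; 5 (3S)-4,4,4-trichloro-3-methylbutanoic acid
Product: 15 tert-butyl (2R,4S,5R)-3,3-dimethyl-4-nitro-1-[(3S)-4,4,4-trichloro-3-methylbutanoyl]-5-[(2R)-3,3,3-trichloro-2-methylpropyl]pyrrolidine-2-carboxylate, via acid chloride 14 (not isolated)
Conditions: 5, 1-chloro-N,N,2-trimethylprop-1-en-1-amine, CH2Cl2, 0 °C to rt; then 13, pyridine, DMAP (cat.), 0 °C to rt
Reagents that add atoms: none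
Why: Neutral conversion of 5 into its acid chloride and acylation of the hindered secondary amine (amide formation) should install the side chain and block retro-Mannich opening of the β-nitro amine without touching a stereocentre.

**Step 10**
Reactants: 15
Product: 17 tert-butyl (2R,5R)-3,3-dimethyl-4-oxo-1-[(3S)-4,4,4-trichloro-3-methylbutanoyl]-5-[(2R)-3,3,3-trichloro-2-methylpropyl]pyrrolidine-2-carboxylate, via potassium nitronate 16 (not isolated)
Conditions: KOtBu (1.05 equiv), THF, −78 °C; O3/O2, CH2Cl2–MeOH, −78 °C; N2 purge; pH 7 buffer at −78 °C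
Reagents that add atoms: ozone, [O-][O+]=O
Why: The oxidative Nef reaction (ozonolysis of the nitronate C=N bond) should turn C4–NO2 into the C4 ketone in the cold, where the new α-amido ketone centre C5 should not enolize; both C4 epimers of 15 converge.

**Step 11**
Reactants: 17
Product: 18 (2R,5R)-3,3-dimethyl-4-oxo-1-[(3S)-4,4,4-trichloro-3-methylbutanoyl]-5-[(2R)-3,3,3-trichloro-2-methylpropyl]pyrrolidine-2-carboxylic acid
Conditions: TFA/CH2Cl2 (1:3), 0 °C to rt
Reagents that add atoms: none
Why: Acidolysis of the tert-butyl ester (E1 loss of isobutene) should free the C2 acid without base, so the enolizable C5 centre is preserved.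

**Step 12**
Reactants: 18
Product: 20 (2R)-5-hydroxy-4,4-dimethyl-1-[(3S)-4,4,4-trichloro-3-methylbutanoyl]-2-[(2R)-3,3,3-trichloro-2-methylpropyl]pyrrolidin-3-one (C5 epimers), via hemiaminal acetate 19 (not isolated)
Conditions: PhI(OAc)2 (1.5 equiv), I2 (0.5 equiv), CH2Cl2, visible light, rt; then H2O/THF, rt
Reagents that add atoms: water, O
Why: Radical oxidative decarboxylation of an N-acyl α-amino acid (acyl hypoiodite, C2 radical, N-acyliminium ion) should give the N,O-acetal, because the quaternary C3 rules out enamide formation and the cation can only be trapped at C2; C5 is not involved.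

**Step 13**
Reactants: 20
Product: 21 (5R)-3,3-dimethyl-1-[(3S)-4,4,4-trichloro-3-methylbutanoyl]-5-[(2R)-3,3,3-trichloro-2-methylpropyl]pyrrolidine-2,4-dione
Conditions: Dess–Martin periodinane, CH2Cl2, 0 °C to rt
Reagents that add atoms: none
Why: Oxidation of the N-acyl hemiaminal to the imide carbonyl (alcohol oxidation) under neutral conditions should complete the C2 lactam carbonyl without epimerizing C5.

**Compound list**

1 | (2R)-bornane-10,2-sultam [(1S)-(−)-2,10-camphorsultam] | CC1(C)[C@@H]2CC[C@]13CS(=O)(=O)N[C@@H]3C2 | starting material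
2 | (E)-but-2-enoyl chloride | C/C=C/C(=O)Cl | starting material
3 | (2R)-N-[(E)-but-2-enoyl]bornane-10,2-sultam | CC1(C)[C@@H]2CC[C@]13CS(=O)(=O)N(C(=O)/C=C/C)[C@@H]3C2 | intermediate
4 | (2R)-N-[(3S)-4,4,4-trichloro-3-methylbutanoyl]bornane-10,2-sultam | CC1(C)[C@@H]2CC[C@]13CS(=O)(=O)N(C(=O)C[C@H](C)C(Cl)(Cl)Cl)[C@@H]3C2 | intermediate
5 | (3S)-4,4,4-trichloro-3-methylbutanoic acid | OC(=O)C[C@H](C)C(Cl)(Cl)Cl | intermediate
6 | (2S)-bornane-10,2-sultam [(1R)-(+)-2,10-camphorsultam] | CC1(C)[C@H]2CC[C@@]13CS(=O)(=O)N[C@H]3C2 | starting material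
7 | (2S)-N-[(E)-but-2-enoyl]bornane-10,2-sultam | CC1(C)[C@H]2CC[C@@]13CS(=O)(=O)N(C(=O)/C=C/C)[C@H]3C2 | intermediate
8 | (2S)-N-[(3R)-4,4,4-trichloro-3-methylbutanoyl]bornane-10,2-sultam | CC1(C)[C@H]2CC[C@@]13CS(=O)(=O)N(C(=O)C[C@@H](C)C(Cl)(Cl)Cl)[C@H]3C2 | intermediate
9 | (3R)-4,4,4-trichloro-3-methylbutanal | O=CC[C@@H](C)C(Cl)(Cl)Cl | intermediate
10 | glycine tert-butyl ester hydrochloride | Cl.NCC(=O)OC(C)(C)C | starting material
11 | tert-butyl N-[(1E,3R)-4,4,4-trichloro-3-methylbutylidene]glycinate | CC(C)(C)OC(=O)C/N=C/C[C@@H](C)C(Cl)(Cl)Cl | intermediate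
12 | 2-methyl-1-nitroprop-1-ene | CC(C)=C[N+](=O)[O-] | starting material
13 | tert-butyl (2R,4S,5R)-3,3-dimethyl-4-nitro-5-[(2R)-3,3,3-trichloro-2-methylpropyl]pyrrolidine-2-carboxylate | C[C@H](C[C@@H]1[C@@H]([N+](=O)[O-])C(C)(C)[C@H](C(=O)OC(C)(C)C)N1)C(Cl)(Cl)Cl | intermediate
14 | (3S)-4,4,4-trichloro-3-methylbutanoyl chloride (not isolated) | ClC(=O)C[C@H](C)C(Cl)(Cl)Cl | intermediate
15 | tert-butyl (2R,4S,5R)-3,3-dimethyl-4-nitro-1-[(3S)-4,4,4-trichloro-3-methylbutanoyl]-5-[(2R)-3,3,3-trichloro-2-methylpropyl]pyrrolidine-2-carboxylate | C[C@H](C[C@@H]1[C@@H]([N+](=O)[O-])C(C)(C)[C@H](C(=O)OC(C)(C)C)N1C(=O)C[C@H](C)C(Cl)(Cl)Cl)C(Cl)(Cl)Cl | intermediate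
16 | potassium nitronate of 15 at C4 (not isolated) | [K+].C[C@H](C[C@@H]1C(=[N+]([O-])[O-])C(C)(C)[C@H](C(=O)OC(C)(C)C)N1C(=O)C[C@H](C)C(Cl)(Cl)Cl)C(Cl)(Cl)Cl | intermediate
17 | tert-butyl (2R,5R)-3,3-dimethyl-4-oxo-1-[(3S)-4,4,4-trichloro-3-methylbutanoyl]-5-[(2R)-3,3,3-trichloro-2-methylpropyl]pyrrolidine-2-carboxylate | C[C@H](C[C@@H]1C(=O)C(C)(C)[C@H](C(=O)OC(C)(C)C)N1C(=O)C[C@H](C)C(Cl)(Cl)Cl)C(Cl)(Cl)Cl | intermediate
18 | (2R,5R)-3,3-dimethyl-4-oxo-1-[(3S)-4,4,4-trichloro-3-methylbutanoyl]-5-[(2R)-3,3,3-trichloro-2-methylpropyl]pyrrolidine-2-carboxylic acid | C[C@H](C[C@@H]1C(=O)C(C)(C)[C@H](C(=O)O)N1C(=O)C[C@H](C)C(Cl)(Cl)Cl)C(Cl)(Cl)Cl | intermediate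
19 | (5R)-3,3-dimethyl-4-oxo-1-[(3S)-4,4,4-trichloro-3-methylbutanoyl]-5-[(2R)-3,3,3-trichloro-2-methylpropyl]pyrrolidin-2-yl acetate (C2 epimers, not isolated) | C[C@H](C[C@@H]1C(=O)C(C)(C)C(OC(C)=O)N1C(=O)C[C@H](C)C(Cl)(Cl)Cl)C(Cl)(Cl)Cl | intermediate
20 | (2R)-5-hydroxy-4,4-dimethyl-1-[(3S)-4,4,4-trichloro-3-methylbutanoyl]-2-[(2R)-3,3,3-trichloro-2-methylpropyl]pyrrolidin-3-one (C5 epimers) | C[C@H](C[C@@H]1C(=O)C(C)(C)C(O)N1C(=O)C[C@H](C)C(Cl)(Cl)Cl)C(Cl)(Cl)Cl | intermediate
21 | (5R)-3,3-dimethyl-1-[(3S)-4,4,4-trichloro-3-methylbutanoyl]-5-[(2R)-3,3,3-trichloro-2-methylpropyl]pyrrolidine-2,4-dione | C[C@H](C[C@@H]1C(=O)C(C)(C)C(=O)N1C(=O)C[C@H](C)C(Cl)(Cl)Cl)C(Cl)(Cl)Cl | target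

**Step count and risks**

Total step count: 13. Longest linear sequence: 10 steps (steps 4 to 13, from sultam 6 to target 21); steps 1 to 3 join at step 9.

Steps most likely to fail:

1. Step 8. The Michael event onto the β,β-disubstituted nitroalkene may be slow, so that enamine tautomerization and hydrolysis of the aliphatic imine compete, and facial control by the ligand may be incomplete. Fallback: the same two bonds are made stepwise. Setting out from 12 and purchased tert-butyl N-(diphenylmethylidene)glycinate, an asymmetric phase-transfer Michael addition (cinchona-derived quaternary ammonium bromide of the series that gives 2R, CsOH·H2O, toluene/CH2Cl2, −60 °C) forms C2–C3 and should give tert-butyl (2R)-2-[(diphenylmethylidene)amino]-3,3-dimethyl-4-nitrobutanoate F1. Aqueous citric acid in THF then removes the benzophenone group to give tert-butyl (2R)-2-amino-3,3-dimethyl-4-nitrobutanoate F2. Condensation of F2 with aldehyde 9 (MgSO4, CH2Cl2) gives tert-butyl (2R)-3,3-dimethyl-4-nitro-2-{[(1E,3R)-4,4,4-trichloro-3-methylbutylidene]amino}butanoate F3, which should close the C4–C5 bond by reversible intramolecular nitro-Mannich reaction (Et3N cat.), the C2 centre relaying to the 2,5-cis isomer under thermodynamic control. The fallback comes back to the route at 13.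

2. Step 10. Deprotonation at the hindered C4–H may be incomplete, the nitronate may open the ring by β-elimination of the amide nitrogen, and residual alkoxide may epimerize C5 on warming. Fallback: the nitro group is taken to the ketone through the oxime without ozone or alkoxide. Setting out from 15, DBU and benzyl bromide in MeCN at rt O-benzylate the nitronate to the O-benzyl nitronic ester of 15 F4, which should fragment (as in the Hass–Bender oxidation) to benzaldehyde and tert-butyl (2R,5R)-4-(hydroxyimino)-3,3-dimethyl-1-[(3S)-4,4,4-trichloro-3-methylbutanoyl]-5-[(2R)-3,3,3-trichloro-2-methylpropyl]pyrrolidine-2-carboxylate F5. Transoximation of F5 with aqueous glyoxylic acid under mildly acidic conditions comes back to the route at 17.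

3. Step 12. The C2 radical may abstract chlorine from a CCl3 group, and iodine may attack the enolizable C5 position before the radical is oxidized to the N-acyliminium ion. Fallback: a non-radical Curtius degradation. Setting out from 18, diphenylphosphoryl azide and Et3N in toluene at 0 °C should give (2R,5R)-3,3-dimethyl-4-oxo-1-[(3S)-4,4,4-trichloro-3-methylbutanoyl]-5-[(2R)-3,3,3-trichloro-2-methylpropyl]pyrrolidine-2-carbonyl azide F6. Warming to 80 °C rearranges F6 with retention to (2R,5S)-5-isocyanato-4,4-dimethyl-1-[(3S)-4,4,4-trichloro-3-methylbutanoyl]-2-[(2R)-3,3,3-trichloro-2-methylpropyl]pyrrolidin-3-one F7. Hydrolysis of F7 in aqueous HCl/THF, with loss of carbon dioxide and ammonia from the geminal amino amide, comes back to the route at 20.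

**Further compounds**

F1 | step 8 | tert-butyl (2R)-2-[(diphenylmethylidene)amino]-3,3-dimethyl-4-nitrobutanoate | CC(C)(C)OC(=O)[C@H](N=C(c1ccccc1)c1ccccc1)C(C)(C)C[N+](=O)[O-]
F2 | step 8 | tert-butyl (2R)-2-amino-3,3-dimethyl-4-nitrobutanoate | CC(C)(C)OC(=O)[C@H](N)C(C)(C)C[N+](=O)[O-]
F3 | step 8 | tert-butyl (2R)-3,3-dimethyl-4-nitro-2-{[(1E,3R)-4,4,4-trichloro-3-methylbutylidene]amino}butanoate | CC(C)(C)OC(=O)[C@H](/N=C/C[C@@H](C)C(Cl)(Cl)Cl)C(C)(C)C[N+](=O)[O-]
F4 | step 10 | O-benzyl nitronic ester of 15 | C[C@H](C[C@@H]1C(=[N+]([O-])OCc2ccccc2)C(C)(C)[C@H](C(=O)OC(C)(C)C)N1C(=O)C[C@H](C)C(Cl)(Cl)Cl)C(Cl)(Cl)Cl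
F5 | step 10 | tert-butyl (2R,5R)-4-(hydroxyimino)-3,3-dimethyl-1-[(3S)-4,4,4-trichloro-3-methylbutanoyl]-5-[(2R)-3,3,3-trichloro-2-methylpropyl]pyrrolidine-2-carboxylate | C[C@H](C[C@@H]1C(=NO)C(C)(C)[C@H](C(=O)OC(C)(C)C)N1C(=O)C[C@H](C)C(Cl)(Cl)Cl)C(Cl)(Cl)Cl
F6 | step 12 | (2R,5R)-3,3-dimethyl-4-oxo-1-[(3S)-4,4,4-trichloro-3-methylbutanoyl]-5-[(2R)-3,3,3-trichloro-2-methylpropyl]pyrrolidine-2-carbonyl azide | C[C@H](C[C@@H]1C(=O)C(C)(C)[C@H](C(=O)N=[N+]=[N-])N1C(=O)C[C@H](C)C(Cl)(Cl)Cl)C(Cl)(Cl)Cl
F7 | step 12 | (2R,5S)-5-isocyanato-4,4-dimethyl-1-[(3S)-4,4,4-trichloro-3-methylbutanoyl]-2-[(2R)-3,3,3-trichloro-2-methylpropyl]pyrrolidin-3-one | C[C@H](C[C@@H]1C(=O)C(C)(C)[C@H](N=C=O)N1C(=O)C[C@H](C)C(Cl)(Cl)Cl)C(Cl)(Cl)Cl
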